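**Retrosynthetic overview**

1. Target 15 is (4S,5S)-4,5-dihydroxy-5-[(1S)-1-hydroxyheptadecyl]cyclopent-2-en-1-one; the last step removes an acetonide (O4/O5) and a silyl ether (C1′) from enone 14.
2. Key disconnection: the C1(=O)–C2(H)= bond of the enone. Enone 14 is opened to its isomer, 4-alkynal 13 (C1 as a formyl group on C5, C2≡C3 as an ethynyl group on C4), and closed by rhodium-catalysed intramolecular trans-hydroacylation, a polarity-reversed (acyl-metal) union of the aldehyde carbon with the alkyne terminus that loses no atom.
3. Enabling feature: the formyl carbon and the alkyne terminus are 1,4-related and held syn on the cis-1,3-dioxolane ring that ties O4 and O5 together; C5 is fully substituted (no α-hydrogen) and C4 carries an ether oxygen beside the alkyne.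
4. Alkynal 13 comes from 2,3-O-isopropylidene-L-erythronolactone 5: a lactone-enolate aldol with heptadecanal 6 sets C5 and C1′ in one step under control of C4; the lactone carbonyl becomes C1, the lactone CH2O carbon becomes C3 (oxidation, then Ohira–Bestmann homologation adds C2).
5. Lactone 5 comes from L-arabinose 1 (acetonide, periodate cleavage, lactol oxidation). Ring order: dioxolane (step 1), furanose/lactone ring (steps 2 and 3, opened in step 6), cyclopentenone last (step 10).

Key step: step 10

Remark on the chemistry: locants C1–C5 and C1′ are those of the target. The CIP descriptor of C5 changes from S to R on silylation (compounds 9–14), and that of C4 is R only in aldehyde 11; both are priority changes, no centre is inverted.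

**Route**

Step 1
Reactants: 1 L-arabinose
Product: 2 3,4-O-isopropylidene-L-arabinopyranose
Conditions: 2,2-dimethoxypropane, TsOH·H2O (cat.), DMF, rt
Reagents that add atoms: 2,2-dimethoxypropane, COC(C)(C)OC
Why: Acid-catalysed transacetalisation in which only the cis-related O3/O4 pair of the pyranose can span a five-membered acetonide, leaving the C1/C2 glycol free and touching no stereocentre.

Step 2
Reactants: 2 3,4-O-isopropylidene-L-arabinopyranose
Product: 4 2,3-O-isopropylidene-L-erythrofuranose, via 4-O-formyl-2,3-O-isopropylidene-L-erythrose 3 (not isolated)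
Conditions: NaIO4, H2O, 0 °C to rt; then Na2CO3, rt
Reagents that add atoms: none
Why: Malaprade glycol cleavage of the C1–C2 bond leaves C1 as a formate on O5, and carbonate hydrolysis of that formate lets the freed hydroxyl close the furanose lactol, so that C3 and C4 of arabinose become the untouched C2 and C3 of L-erythrose.

Step 3
Reactants: 4 2,3-O-isopropylidene-L-erythrofuranose
Product: 5 2,3-O-isopropylidene-L-erythronolactone, (3aS,6aS)-2,2-dimethyldihydrofuro[3,4-d][1,3]dioxol-4(3aH)-one
Conditions: TEMPO (cat.), PhI(OAc)2, CH2Cl2, rt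
Reagents that add atoms: none
Why: Oxoammonium (TEMPO) oxidation of the hemiacetal C–H should give the γ-lactone without touching the acetonide or either stereocentre.

Step 4
Reactants: 5 2,3-O-isopropylidene-L-erythronolactone; 6 heptadecanal
Product: 8 (3aS,6aS)-3a-[(1S)-1-hydroxyheptadecyl]-2,2-dimethyldihydrofuro[3,4-d][1,3]dioxol-4(3aH)-one, via lithium enolate 7 (not isolated)
Conditions: LiN(i-Pr)2, THF, −78 °C; then 6, −78 °C; AcOH quench at −78 °C
Reagents that add atoms: none
Why: Lithium enolate aldol addition in which the aldehyde can only enter on the convex face of the ring-fused enolate, opposite the dioxolane, so that the acetonide stays cis-fused and the quaternary carbon (C5) is fixed by C4, while a closed Zimmerman–Traxler chair with the hexadecyl chain equatorial and pointing away from the bicycle (ring-locked E-type enolate, anti sense) should set the (S)-carbinol C1′; β-loss of the acetonide oxygen from the enolate is kept slow at −78 °C.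

Step 5
Reactants: 8 aldol adduct
Product: 9 (3aR,6aS)-3a-[(1S)-1-(tert-butyldimethylsilyloxy)heptadecyl]-2,2-dimethyldihydrofuro[3,4-d][1,3]dioxol-4(3aH)-one
Conditions: TBSOTf, 2,6-lutidine, CH2Cl2, 0 °C
Reagents that add atoms: tert-butyldimethylsilyl trifluoromethanesulfonate, CC(C)(C)[Si](C)(C)OS(=O)(=O)C(F)(F)F
Why: Silyl triflate silylation of the hindered secondary alcohol protects C1′–OH so that it cannot form a lactol or lactone with the carbonyl groups made later, and the group is chosen to leave together with the acetonide in the final acid step.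

Step 6
Reactants: 9 silylated lactone
Product: 10 (4R,5S)-4-[(1S)-1-(tert-butyldimethylsilyloxy)heptadecyl]-5-(hydroxymethyl)-N-methoxy-N,2,2-trimethyl-1,3-dioxolane-4-carboxamide
Conditions: MeNH(OMe)·HCl, AlMe3, CH2Cl2, 0 °C to rt
Reagents that add atoms: N,O-dimethylhydroxylamine hydrochloride, CNOC.Cl
Why: Weinreb aminolysis of the lactone by the aluminium amide made in the flask should open the ring to the N-methoxy-N-methylamide and free the primary alcohol, which is oxidised at once to forestall re-lactonisation.

Step 7
Reactants: 10 hydroxy Weinreb amide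
Product: 11 (4R,5R)-4-[(1S)-1-(tert-butyldimethylsilyloxy)heptadecyl]-5-formyl-N-methoxy-N,2,2-trimethyl-1,3-dioxolane-4-carboxamide
Conditions: Dess–Martin periodinane, CH2Cl2, 0 °C to rt
Reagents that add atoms: none
Why: Dess–Martin oxidation takes the primary alcohol to the aldehyde under near-neutral conditions, and the formyl group already sits trans to the bulky silyloxyalkyl branch on the dioxolane, so epimerisation at C4 has no driving force.

Step 8
Reactants: 11 aldehyde
Product: 12 (4R,5S)-4-[(1S)-1-(tert-butyldimethylsilyloxy)heptadecyl]-5-ethynyl-N-methoxy-N,2,2-trimethyl-1,3-dioxolane-4-carboxamide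
Conditions: dimethyl (1-diazo-2-oxopropyl)phosphonate, K2CO3, MeOH, 0 °C to rt
Reagents that add atoms: dimethyl (1-diazo-2-oxopropyl)phosphonate, CC(=O)C(=[N+]=[N-])P(=O)(OC)OC
Why: Ohira–Bestmann (Seyferth–Gilbert) homologation, in which the diazomethylphosphonate anion released by methanolysis adds to the aldehyde and loss of phosphate and N2 with 1,2-hydrogen shift should give the terminal alkyne with C4 unchanged.

Step 9
Reactants: 12 alkynyl Weinreb amide
Product: 13 (4R,5S)-4-[(1S)-1-(tert-butyldimethylsilyloxy)heptadecyl]-5-ethynyl-2,2-dimethyl-1,3-dioxolane-4-carbaldehyde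
Conditions: i-Bu2AlH, THF, −78 °C
Reagents that add atoms: none
Why: Weinreb amide reduction stops at the aldehyde level because the hydride adduct stays chelated until work-up, and the new formyl group sits on a fully substituted carbon and cannot epimerise.

Step 10
Reactants: 13 4-alkynal
Product: 14 (3aR,6aS)-3a-[(1S)-1-(tert-butyldimethylsilyloxy)heptadecyl]-2,2-dimethyl-3a,6a-dihydro-4H-cyclopenta[d][1,3]dioxol-4-one
Conditions: [Rh(dppe)]2(BF4)2 (5 mol %; dppe = Ph2PCH2CH2PPh2), acetone, rt, Ar
Reagents that add atoms: none
Why: Oxidative addition of the formyl C–H bond to the cationic monovalent rhodium centre gives an acyl hydride of trivalent rhodium; the tethered alkyne then inserts into Rh–H with hydrogen going to the internal alkyne carbon in a net trans sense, and C(acyl)–C(alkenyl) reductive elimination from the resulting six-membered rhodacycle forms the C1–C2 bond, releases the cis-enone and returns monovalent rhodium. The closest known reaction type is the rhodium-catalysed intramolecular trans-hydroacylation of 4-alkynals to cyclopent-2-enones, documented for 4-alkynals with an ether oxygen at C3; with a terminal alkyne an alkyne-to-vinylidene shift followed by acyl migration is a second pathway that leads to the same enone. The cyclopentenone is closed in a formal 5-endo-dig mode, both alkyne carbons ending inside the ring and the acyl carbon bonding to the alkyne terminus. No stereocentre is created: C1′, C4 and C5 pass through unchanged, since C5 is quaternary and the conditions are neutral. The selectivity needed is chemoselectivity for trans-hydroacylation over cis-hydroacylation (which would give a strained alkylidenecyclobutanone), decarbonylation and alkyne oligomerisation; it is secured by the cis-dioxolane that holds formyl and ethynyl groups syn within bonding distance, by the fully substituted α-carbon (no aldol, Thorpe–Ingold acceleration) and by the propargylic ether oxygen that can bind rhodium beside the alkyne.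

Step 11
Reactants: 14 protected enone
Product: 15 (4S,5S)-4,5-dihydroxy-5-[(1S)-1-hydroxyheptadecyl]cyclopent-2-en-1-one
Conditions: CF3CO2H/H2O, 0 °C to rt
Reagents that add atoms: none
Why: Acid hydrolysis should cleave the acetonide and the silyl ether in one operation while avoiding base, under which retro-aldol cleavage and β-elimination of the 4-hydroxyl would threaten the product, and no stereocentre is involved.

**Compound list**

1 | L-arabinose (drawn open-chain) | O=C[C@H](O)[C@@H](O)[C@@H](O)CO | starting material
2 | 3,4-O-isopropylidene-L-arabinopyranose (mutarotating hemiacetal, anomeric centre left open) | OC1OC[C@@H]2OC(C)(C)O[C@@H]2[C@H]1O | intermediate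
3 | 4-O-formyl-2,3-O-isopropylidene-aldehydo-L-erythrose | O=COC[C@@H]1OC(C)(C)O[C@@H]1C=O | intermediate (not isolated)
4 | 2,3-O-isopropylidene-L-erythrofuranose (lactol, anomeric centre left open) | OC1OC[C@@H]2OC(C)(C)O[C@H]12 | intermediate
5 | 2,3-O-isopropylidene-L-erythronolactone, (3aS,6aS)-2,2-dimethyldihydrofuro[3,4-d][1,3]dioxol-4(3aH)-one | O=C1OC[C@@H]2OC(C)(C)O[C@H]12 | intermediate
6 | heptadecanal | CCCCCCCCCCCCCCCCC=O | starting material
7 | lithium enolate of 5 | [Li]OC1=C2OC(C)(C)O[C@H]2CO1 | intermediate (not isolated)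
8 | (3aS,6aS)-3a-[(1S)-1-hydroxyheptadecyl]-2,2-dimethyldihydrofuro[3,4-d][1,3]dioxol-4(3aH)-one | CCCCCCCCCCCCCCCC[C@H](O)[C@]12OC(C)(C)O[C@H]1COC2=O | intermediate
9 | (3aR,6aS)-3a-[(1S)-1-(tert-butyldimethylsilyloxy)heptadecyl]-2,2-dimethyldihydrofuro[3,4-d][1,3]dioxol-4(3aH)-one | CCCCCCCCCCCCCCCC[C@H](O[Si](C)(C)C(C)(C)C)[C@]12OC(C)(C)O[C@H]1COC2=O | intermediate
10 | (4R,5S)-4-[(1S)-1-(tert-butyldimethylsilyloxy)heptadecyl]-5-(hydroxymethyl)-N-methoxy-N,2,2-trimethyl-1,3-dioxolane-4-carboxamide | CCCCCCCCCCCCCCCC[C@H](O[Si](C)(C)C(C)(C)C)[C@]1(C(=O)N(C)OC)OC(C)(C)O[C@H]1CO | intermediate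
11 | (4R,5R)-4-[(1S)-1-(tert-butyldimethylsilyloxy)heptadecyl]-5-formyl-N-methoxy-N,2,2-trimethyl-1,3-dioxolane-4-carboxamide | CCCCCCCCCCCCCCCC[C@H](O[Si](C)(C)C(C)(C)C)[C@]1(C(=O)N(C)OC)OC(C)(C)O[C@H]1C=O | intermediate
12 | (4R,5S)-4-[(1S)-1-(tert-butyldimethylsilyloxy)heptadecyl]-5-ethynyl-N-methoxy-N,2,2-trimethyl-1,3-dioxolane-4-carboxamide | CCCCCCCCCCCCCCCC[C@H](O[Si](C)(C)C(C)(C)C)[C@]1(C(=O)N(C)OC)OC(C)(C)O[C@H]1C#C | intermediate
13 | (4R,5S)-4-[(1S)-1-(tert-butyldimethylsilyloxy)heptadecyl]-5-ethynyl-2,2-dimethyl-1,3-dioxolane-4-carbaldehyde | CCCCCCCCCCCCCCCC[C@H](O[Si](C)(C)C(C)(C)C)[C@]1(C=O)OC(C)(C)O[C@H]1C#C | intermediate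
14 | (3aR,6aS)-3a-[(1S)-1-(tert-butyldimethylsilyloxy)heptadecyl]-2,2-dimethyl-3a,6a-dihydro-4H-cyclopenta[d][1,3]dioxol-4-one | CCCCCCCCCCCCCCCC[C@H](O[Si](C)(C)C(C)(C)C)[C@]12OC(C)(C)O[C@H]1C=CC2=O | intermediate
15 | (4S,5S)-4,5-dihydroxy-5-[(1S)-1-hydroxyheptadecyl]cyclopent-2-en-1-one | CCCCCCCCCCCCCCCC[C@H](O)[C@@]1(O)C(=O)C=C[C@@H]1O | target

**Step count and risks**

Total step count: 11. Longest linear sequence: 11 steps (from L-arabinose 1; heptadecanal 6 enters at step 4).

Steps most likely to fail:

1. Step 10 (ring closure). The terminal alkyne may divert the catalyst (vinylidene formation, alkyne oligomerisation), or the hindered acyl rhodium hydride may lose CO before C–C bond formation. The fallback replaces hydroacylation by a reductive vinyl–carbonyl coupling and sets out from aldehyde 11. Stork–Zhao olefination (Ph3P=CHI from (iodomethyl)triphenylphosphonium iodide and NaN(SiMe3)2, THF, −78 °C) should give the (Z)-vinyl iodide Weinreb amide F1. Reduction with i-Bu2AlH (THF, −78 °C) should give the (Z)-iodoalkenyl aldehyde F2. An intramolecular Nozaki–Hiyama–Kishi reaction (CrCl2, NiCl2 cat., DMF, rt) should close the same C1–C2 bond to give the ring-fused cyclopentenol F3 as either carbinol epimer, and Dess–Martin oxidation comes back to the route at enone 14.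

2. Step 4 (aldol). The acetonide oxygen may be lost from the lithium enolate by β-elimination before C–C bond formation, or facial selectivity at the aldehyde carbon may be poor, giving a mixture of C1′ epimers. The fallback sets out from lactone 5. Internal-quench silylation (LiN(i-Pr)2 added to 5 and Me3SiCl in THF at −78 °C) traps the enolate as the silyl ketene acetal F4. A Mukaiyama aldol addition to 6 (BF3·OEt2, CH2Cl2, −78 °C) should give 8 together with its C1′ epimer. The mixture is oxidised (Dess–Martin periodinane) to the non-enolisable β-keto lactone F5. Corey–Bakshi–Shibata reduction with (R)-2-methyl-CBS-oxazaborolidine and BH3·SMe2 (quaternary carbon as the large group, n-alkyl chain as the small group) should then set (S)-C1′ under reagent control and come back to the route at 8.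

3. Step 6 (lactone opening). Aminolysis of the hindered lactone carbonyl may be incomplete, and the γ-hydroxy amide may re-close to the lactone with loss of the amine before it is oxidised. The fallback masks the formyl carbon as a vinyl group and sets out from lactone 9. Reduction with i-Bu2AlH (CH2Cl2, −78 °C) should give the lactol F6. Wittig methylenation of its open hydroxy-aldehyde form (Ph3PCH3Br, KOt-Bu, THF) should give the vinyl carbinol F7. Dess–Martin oxidation gives the alkenyl aldehyde F8, and Ohira–Bestmann homologation gives the enyne F9. Chemoselective Lemieux–Johnson cleavage of the vinyl group (OsO4 cat., NaIO4, 2,6-lutidine, dioxane/H2O) comes back to the route at alkynal 13.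

Further compounds
F1 | step 10 | (Z)-vinyl iodide Weinreb amide: 5-[(Z)-2-iodoethenyl] analogue of 12 | CCCCCCCCCCCCCCCC[C@H](O[Si](C)(C)C(C)(C)C)[C@]1(C(=O)N(C)OC)OC(C)(C)O[C@H]1/C=C\I
F2 | step 10 | (Z)-iodoalkenyl aldehyde: 5-[(Z)-2-iodoethenyl] analogue of 13 | CCCCCCCCCCCCCCCC[C@H](O[Si](C)(C)C(C)(C)C)[C@]1(C=O)OC(C)(C)O[C@H]1/C=C\I
F3 | step 10 | ring-fused cyclopentenol: 4-hydroxy analogue of 14 (carbinol centre left open) | CCCCCCCCCCCCCCCC[C@H](O[Si](C)(C)C(C)(C)C)[C@]12OC(C)(C)O[C@H]1C=CC2O
F4 | step 4 | trimethylsilyl ketene acetal of lactone 5 | C[Si](C)(C)OC1=C2OC(C)(C)O[C@H]2CO1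
F5 | step 4 | β-keto lactone: 3a-heptadecanoyl analogue of 8 | CCCCCCCCCCCCCCCCC(=O)[C@]12OC(C)(C)O[C@H]1COC2=O
F6 | step 6 | lactol from 9 (anomeric centre left open) | CCCCCCCCCCCCCCCC[C@H](O[Si](C)(C)C(C)(C)C)[C@]12OC(C)(C)O[C@H]1COC2O
F7 | step 6 | vinyl carbinol: 4-ethenyl-5-(hydroxymethyl)dioxolane | CCCCCCCCCCCCCCCC[C@H](O[Si](C)(C)C(C)(C)C)[C@]1(C=C)OC(C)(C)O[C@H]1CO
F8 | step 6 | alkenyl aldehyde: 4-ethenyl-5-formyldioxolane | CCCCCCCCCCCCCCCC[C@H](O[Si](C)(C)C(C)(C)C)[C@]1(C=C)OC(C)(C)O[C@H]1C=O
F9 | step 6 | enyne: 4-ethenyl-5-ethynyldioxolane | CCCCCCCCCCCCCCCC[C@H](O[Si](C)(C)C(C)(C)C)[C@]1(C=C)OC(C)(C)O[C@H]1C#C
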